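**Strategy.** The seven-membered ring (C1, C5–C10 in daucane numbering, defined below) hides a cyclohepta-1,4-diene: the C5–C6 carbinol edge and the C8–C9 epoxide edge flank C7H2. It is closed last by a rhodium-catalysed cyclopropanation/divinylcyclopropane Cope cascade. A vinylcarbenoid (C8–C10) adds to the terminal alkene (C6=C7) of a 1-vinylcyclopentene made from (S)-terpinen-4-ol. Strain release in the resulting cis-divinylcyclopropane forges C1–C10 and sets the quaternary C1 under catalyst control. Hydroboration (C5–H, C6–OH), ester-to-methyl reduction at C8, hydroxyl-directed epoxidation and veratroylation finish the route.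

Key step: step 5

Remark on numbering: C1 = quaternary ring-fusion carbon (CH3), C2, C3 = ring CH2, C4 = carbinol carbon (isopropyl), C5 = ring-fusion CH, C6 = acyloxy carbon, C7 = CH2, C8 = methyl-bearing epoxide carbon, C9 = epoxide CH, C10 = CH2; α = face of C5–H, β = face of the C1 methyl.
Remark (assumption): (S)-terpinen-4-ol is taken as the commercial single enantiomer.
Remark (assumption): the facial sense of Rh2(S-DOSP)4 is assigned by analogy with the established outcome of donor/acceptor carbenoid cyclopropanation of monosubstituted alkenes.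

**Step 1**
Reactants: 1 (S)-terpinen-4-ol
Product: 2 (S)-triethyl[(1-isopropyl-4-methylcyclohex-3-en-1-yl)oxy]silane
Conditions: Et3SiOTf, 2,6-lutidine, CH2Cl2, −78 to 0 °C
Reagents that add atoms: triethylsilyl trifluoromethanesulfonate, CC[Si](CC)(CC)OS(=O)(=O)C(F)(F)F
Why: Silylation of a hindered tertiary alcohol with a silyl triflate; the ether prevents O–H insertion in step 5 and adds bulk to the β-face for step 6, and the carbinol configuration is untouched.

**Step 2**
Reactants: 2 (S)-triethyl[(1-isopropyl-4-methylcyclohex-3-en-1-yl)oxy]silane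
Product: 4 (R)-5-isopropyl-2-methyl-5-(triethylsilyloxy)cyclopent-1-ene-1-carbaldehyde, via keto aldehyde 3 (not isolated)
Conditions: O3, CH2Cl2, −78 °C; Me2S, −78 °C to rt; then piperidine, AcOH (0.3 equiv each), toluene, 60 °C
Reagents that add atoms: ozone, [O-][O+]=O
Why: Ozonolysis with reductive work-up followed by amine-catalysed intramolecular aldol condensation (aldehyde enamine onto the methyl ketone, five-membered ring, loss of water from the free tertiary aldol hydroxyl) should give the conjugated enal; the carbinol centre is not touched (its descriptor changes from S to R only through the priority rules).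

**Step 3**
Reactants: 4 (R)-5-isopropyl-2-methyl-5-(triethylsilyloxy)cyclopent-1-ene-1-carbaldehyde; 5 methyltriphenylphosphonium bromide
Product: 6 (R)-triethyl[(1-isopropyl-3-methyl-2-vinylcyclopent-2-en-1-yl)oxy]silane
Conditions: 5, KN(SiMe3)2, THF, 0 °C; then 4, −78 °C to rt
Reagents that add atoms: none
Why: Wittig methylenation of the hindered but non-enolisable enal should give the 1-vinylcyclopentene (C1=C5–C6=C7 diene); no stereocentre is formed.

**Step 4**
Reactants: 7 methyl but-3-enoate
Product: 8 methyl 2-diazobut-3-enoate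
Conditions: p-ABSA, DBU, MeCN, 0 °C; kept cold and used at once as a pentane solution
Reagents that add atoms: 4-acetamidobenzenesulfonyl azide (p-ABSA), CC(=O)Nc1ccc(cc1)S(=O)(=O)N=[N+]=[N-]
Why: Regitz diazo transfer to the allylic α-ester methylene through its DBU-generated dienolate; the vinyldiazoacetate cyclises to a pyrazole on standing, hence immediate use.

**Step 5**
Reactants: 6 (R)-triethyl[(1-isopropyl-3-methyl-2-vinylcyclopent-2-en-1-yl)oxy]silane; 8 methyl 2-diazobut-3-enoate
Product: 10 methyl (3R,8aR)-3-isopropyl-8a-methyl-3-(triethylsilyloxy)-1,2,3,5,8,8a-hexahydroazulene-6-carboxylate, via divinylcyclopropane 9 (not isolated)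
Conditions: Rh2(S-DOSP)4 (2 mol %), hexanes, −40 °C to rt, slow addition of 8 (2.5 equiv); then 65 °C
Reagents that add atoms: none
Why: The dirhodium tetraprolinate, Rh2(S-DOSP)4 = dirhodium tetrakis[(S)-N-(4-dodecylphenylsulfonyl)prolinate], turns 8 into a donor/acceptor vinylcarbenoid that cyclopropanates the monosubstituted C6=C7 alkene of 6 end-on, placing the carbenoid vinyl group cis to the cyclopentenyl group in 9; this cis-divinylcyclopropane then undergoes a [3,3]-sigmatropic (Cope) rearrangement through a boat transition state, breaking the strained C6–C8 bond and forming C1–C10. The closest known reaction type is the rhodium-catalysed tandem cyclopropanation/Cope rearrangement of vinyldiazoacetates with dienes (formal [4+3] cycloaddition), which is known for 1-vinylcycloalkenes carrying a methyl group on the reacting ring carbon. The seven-membered ring closes by this concerted sigmatropic ring expansion of the three-membered ring (bond formation between the two alkene termini), not by an ionic or radical cyclisation. The new quaternary stereocentre C1 is controlled by the configuration of the cyclopropane (1S,2S in 9), which the chiral catalyst sets and the boat transition state relays, so that C10 arrives on the face of C1 that carries the C4 isopropyl group. The step needs site selectivity (terminal vinyl over the tetrasubstituted ring alkene and over allylic C–H insertion, secured by the steric demand of the carbenoid), cis diastereoselectivity (inherent to donor/acceptor carbenoids) and facial selectivity (catalyst control over the C4 centre). Warming is planned because the C1 methyl group points into the boat and slows the rearrangement.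

**Step 6**
Reactants: 10 methyl (3R,8aR)-3-isopropyl-8a-methyl-3-(triethylsilyloxy)-1,2,3,5,8,8a-hexahydroazulene-6-carboxylate
Product: 12 methyl (3R,3aS,4S,8aR)-4-hydroxy-3-isopropyl-8a-methyl-3-(triethylsilyloxy)-1,2,3,3a,4,5,8,8a-octahydroazulene-6-carboxylate, via alkylborane 11 (not isolated)
Conditions: BH3·THF (1.3 equiv), THF, 0 °C to rt; then NaBO3·4H2O, H2O, rt
Reagents that add atoms: borane–tetrahydrofuran (boron kept in 11 only), [BH3-][O+]1CCCC1; sodium perborate, [Na+].[Na+].O[B-]1(O)OO[B-](O)(O)OO1
Why: Hydroboration–oxidation: syn addition of H–B across the electron-rich C5=C6 alkene (boron on the less substituted C6, the electron-poor enoate C8=C9 left alone) is expected on the α-face, anti to the C1 methyl and the pseudo-axial C4 silyloxy group, which sets C5–H and C6–B cis, and perborate replaces boron by hydroxyl with retention.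

**Step 7**
Reactants: 12 methyl (3R,3aS,4S,8aR)-4-hydroxy-3-isopropyl-8a-methyl-3-(triethylsilyloxy)-1,2,3,3a,4,5,8,8a-octahydroazulene-6-carboxylate
Product: 13 (3R,3aS,4S,8aR)-6-(hydroxymethyl)-3-isopropyl-8a-methyl-3-(triethylsilyloxy)-1,2,3,3a,4,5,8,8a-octahydroazulen-4-ol
Conditions: i-Bu2AlH (3.5 equiv), CH2Cl2, −78 to 0 °C; aqueous potassium sodium tartrate
Reagents that add atoms: none
Why: 1,2-Reduction of the α,β-unsaturated ester to the primary allylic alcohol by i-Bu2AlH; silyl ether and stereocentres are unaffected.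

**Step 8**
Reactants: 13 (3R,3aS,4S,8aR)-6-(hydroxymethyl)-3-isopropyl-8a-methyl-3-(triethylsilyloxy)-1,2,3,3a,4,5,8,8a-octahydroazulen-4-ol
Product: 15 (3R,3aS,4S,8aR)-3-isopropyl-6,8a-dimethyl-3-(triethylsilyloxy)-1,2,3,3a,4,5,8,8a-octahydroazulen-4-ol, via allylic mesylate 14 (not isolated)
Conditions: MsCl (1.05 equiv), Et3N, THF, −40 °C; then LiEt3BH (4 equiv), −40 °C to rt
Reagents that add atoms: methanesulfonyl chloride (atoms kept in 14 only), CS(=O)(=O)Cl
Why: Selective sulfonylation of the primary allylic hydroxyl (the secondary C6–OH is hindered) and direct SN2 hydride displacement by LiEt3BH (deoxygenation by sulfonate reduction) should give the C8 methyl group without touching a stereocentre.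

**Step 9**
Reactants: 15 (3R,3aS,4S,8aR)-3-isopropyl-6,8a-dimethyl-3-(triethylsilyloxy)-1,2,3,3a,4,5,8,8a-octahydroazulen-4-ol
Product: 16 jaeschkeanadiol, (3R,3aS,4S,8aR)-3-isopropyl-6,8a-dimethyl-1,2,3,3a,4,5,8,8a-octahydroazulene-3,4-diol
Conditions: Bu4NF, THF, 50 °C
Reagents that add atoms: none
Why: Fluoride-mediated cleavage of the tertiary triethylsilyl ether before the acid- and base-sensitive epoxide is present; no stereocentre is involved.

**Step 10**
Reactants: 16 jaeschkeanadiol
Product: 17 (1R,4R,5S,6S,8R,9S)-8,9-epoxydaucane-4,6-diol (8α,9α-epoxide of 16)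
Conditions: VO(acac)2 (5 mol %), t-BuOOH (1.5 equiv, decane solution), CH2Cl2, 0 °C to rt
Reagents that add atoms: tert-butyl hydroperoxide, CC(C)(C)OO
Why: Hydroxyl-directed epoxidation: the homoallylic C6–OH binds vanadium and delivers oxygen to the α-face of C8=C9, syn to itself and anti to the C1 methyl, which sets C8 and C9; the tertiary C4–OH is too remote to direct.

**Step 11**
Reactants: 17 (1R,4R,5S,6S,8R,9S)-8,9-epoxydaucane-4,6-diol; 18 3,4-dimethoxybenzoyl chloride
Product: 19 (1R,4R,5S,6S,8R,9S)-8,9-epoxy-4-hydroxydaucan-6-yl 3,4-dimethoxybenzoate (CNP0251065.1)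
Conditions: 18, Et3N, DMAP (cat.), CH2Cl2, 0 °C to rt
Reagents that add atoms: none
Why: DMAP-catalysed acylation of the only secondary hydroxyl with the acid chloride under basic conditions that spare the epoxide; the tertiary C4–OH does not react and no stereocentre is touched.

**Compound list**
1 | (S)-terpinen-4-ol | CC1=CC[C@](O)(C(C)C)CC1 | starting material
2 | (S)-triethyl[(1-isopropyl-4-methylcyclohex-3-en-1-yl)oxy]silane | CC1=CC[C@](O[Si](CC)(CC)CC)(C(C)C)CC1 | intermediate
3 | (S)-3-isopropyl-6-oxo-3-(triethylsilyloxy)heptanal (keto aldehyde) | O=CC[C@](O[Si](CC)(CC)CC)(C(C)C)CCC(C)=O | intermediate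
4 | (R)-5-isopropyl-2-methyl-5-(triethylsilyloxy)cyclopent-1-ene-1-carbaldehyde | O=CC1=C(C)CC[C@@]1(O[Si](CC)(CC)CC)C(C)C | intermediate
5 | methyltriphenylphosphonium bromide | C[P+](c1ccccc1)(c1ccccc1)c1ccccc1.[Br-] | starting material
6 | (R)-triethyl[(1-isopropyl-3-methyl-2-vinylcyclopent-2-en-1-yl)oxy]silane | C=CC1=C(C)CC[C@@]1(O[Si](CC)(CC)CC)C(C)C | intermediate
7 | methyl but-3-enoate | C=CCC(=O)OC | starting material
8 | methyl 2-diazobut-3-enoate | C=CC(=[N+]=[N-])C(=O)OC | intermediate
9 | methyl (1S,2S)-1-ethenyl-2-[(5R)-5-isopropyl-2-methyl-5-(triethylsilyloxy)cyclopent-1-en-1-yl]cyclopropane-1-carboxylate (divinylcyclopropane) | COC(=O)[C@]1(C=C)C[C@H]1C2=C(C)CC[C@@]2(O[Si](CC)(CC)CC)C(C)C | intermediate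
10 | methyl (3R,8aR)-3-isopropyl-8a-methyl-3-(triethylsilyloxy)-1,2,3,5,8,8a-hexahydroazulene-6-carboxylate | COC(=O)C1=CC[C@@]2(C)CC[C@@](O[Si](CC)(CC)CC)(C(C)C)C2=CC1 | intermediate
11 | C6 monoalkylborane of 12 (BH2 in place of OH, same configuration) | COC(=O)C1=CC[C@@]2(C)CC[C@@](O[Si](CC)(CC)CC)(C(C)C)[C@@H]2[C@@H](B)C1 | intermediate
12 | methyl (3R,3aS,4S,8aR)-4-hydroxy-3-isopropyl-8a-methyl-3-(triethylsilyloxy)-1,2,3,3a,4,5,8,8a-octahydroazulene-6-carboxylate | COC(=O)C1=CC[C@@]2(C)CC[C@@](O[Si](CC)(CC)CC)(C(C)C)[C@@H]2[C@@H](O)C1 | intermediate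
13 | (3R,3aS,4S,8aR)-6-(hydroxymethyl)-3-isopropyl-8a-methyl-3-(triethylsilyloxy)-1,2,3,3a,4,5,8,8a-octahydroazulen-4-ol | OCC1=CC[C@@]2(C)CC[C@@](O[Si](CC)(CC)CC)(C(C)C)[C@@H]2[C@@H](O)C1 | intermediate
14 | primary allylic methanesulfonate of 13 | CS(=O)(=O)OCC1=CC[C@@]2(C)CC[C@@](O[Si](CC)(CC)CC)(C(C)C)[C@@H]2[C@@H](O)C1 | intermediate
15 | (3R,3aS,4S,8aR)-3-isopropyl-6,8a-dimethyl-3-(triethylsilyloxy)-1,2,3,3a,4,5,8,8a-octahydroazulen-4-ol | CC1=CC[C@@]2(C)CC[C@@](O[Si](CC)(CC)CC)(C(C)C)[C@@H]2[C@@H](O)C1 | intermediate
16 | jaeschkeanadiol, (3R,3aS,4S,8aR)-3-isopropyl-6,8a-dimethyl-1,2,3,3a,4,5,8,8a-octahydroazulene-3,4-diol | CC1=CC[C@@]2(C)CC[C@@](O)(C(C)C)[C@@H]2[C@@H](O)C1 | intermediate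
17 | (1R,4R,5S,6S,8R,9S)-8,9-epoxydaucane-4,6-diol | O[C@H]1C[C@@]2(C)O[C@H]2C[C@@]2(C)CC[C@@](O)(C(C)C)[C@H]12 | intermediate
18 | 3,4-dimethoxybenzoyl chloride | COc1ccc(cc1OC)C(Cl)=O | starting material
19 | (1R,4R,5S,6S,8R,9S)-8,9-epoxy-4-hydroxydaucan-6-yl 3,4-dimethoxybenzoate | COc1ccc(C(=O)O[C@H]2C[C@@]3(C)O[C@H]3C[C@@]3(C)CC[C@@](O)(C(C)C)[C@H]23)cc1OC | target

**Step count.** Total: 11 steps. Longest linear sequence: 10 steps (steps 1–3 and 5–11, from 1).

**Steps most likely to fail**

1. Step 5. The carbenoid may be diverted to allylic C–H insertion or dimerisation because the vinyl group is flanked by a quaternary centre. The catalyst preference and the C4 centre may oppose each other and erode facial control at C1; if the sense of induction proves opposite to the assumed one, the enantiomeric catalyst is the first remedy. The Cope step may stall because of the inward-pointing methyl group. Fallback (ring closure by metathesis, known chemistry), setting out from 4 and returning at 15: allylation of 4 with (−)-Ipc2B(allyl) (Et2O, −78 °C; oxidative work-up) should give (1S)-1-[(5R)-5-isopropyl-2-methyl-5-(triethylsilyloxy)cyclopent-1-en-1-yl]but-3-en-1-ol F1. Anionic oxy-Cope rearrangement (KH, 18-crown-6, THF, 0 °C; cold buffered quench) relays the carbinol configuration through a chair transition state to the quaternary C1 and gives (1R,2R,5R)-2-allyl-5-isopropyl-2-methyl-5-(triethylsilyloxy)cyclopentane-1-carbaldehyde F2. Addition of 2-methylallylmagnesium chloride (THF, −78 °C; diastereomers separated) gives (1S)-1-[(1S,2R,5R)-2-allyl-5-isopropyl-2-methyl-5-(triethylsilyloxy)cyclopentyl]-3-methylbut-3-en-1-ol F3. Ring-closing metathesis with the second-generation Grubbs catalyst, (H2IMes)(PCy3)Cl2Ru=CHPh (CH2Cl2, 40 °C), forms C8=C9 and gives 15.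

2. Step 6. Facial selectivity is the weak point: α-face groups (C4 isopropyl, C10) and β-face groups (C1 methyl, C4 silyloxy) are comparably placed around C5=C6, so borane may add mainly from the β-face; slow addition to this hindered alkene could also let borane reduce the enoate.

3. Step 2. The aldehyde enamine carries a β-silyloxy group, so loss of the tertiary silyloxy group, wrong-way dehydration of the aldol (toward C4 instead of C1) or the regioisomeric ketone-enolate aldol may compete. Fallback (addition and elimination separated, with reagent-controlled dehydration), setting out from 3 and returning at 4: amine-catalysed aldol addition at 0 °C (pyrrolidine, PhCO2H, CH2Cl2) is stopped at the β-hydroxy aldehyde (5R)-2-hydroxy-5-isopropyl-2-methyl-5-(triethylsilyloxy)cyclopentane-1-carbaldehyde F4 (diastereomer mixture at the two new centres). Its free tertiary hydroxyl alone is then activated and eliminated with the Burgess reagent (benzene, 50 °C), which cannot touch the silyl ether, to give 4.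

**Further compounds**
F1 | step 5 | (1S)-1-[(5R)-5-isopropyl-2-methyl-5-(triethylsilyloxy)cyclopent-1-en-1-yl]but-3-en-1-ol | C=CC[C@H](O)C1=C(C)CC[C@@]1(O[Si](CC)(CC)CC)C(C)C
F2 | step 5 | (1R,2R,5R)-2-allyl-5-isopropyl-2-methyl-5-(triethylsilyloxy)cyclopentane-1-carbaldehyde | C=CC[C@@]1(C)CC[C@@](O[Si](CC)(CC)CC)(C(C)C)[C@@H]1C=O
F3 | step 5 | (1S)-1-[(1S,2R,5R)-2-allyl-5-isopropyl-2-methyl-5-(triethylsilyloxy)cyclopentyl]-3-methylbut-3-en-1-ol | C=CC[C@@]1(C)CC[C@@](O[Si](CC)(CC)CC)(C(C)C)[C@@H]1[C@@H](O)CC(C)=C
F4 | step 2 | (5R)-2-hydroxy-5-isopropyl-2-methyl-5-(triethylsilyloxy)cyclopentane-1-carbaldehyde | O=CC1C(C)(O)CC[C@@]1(O[Si](CC)(CC)CC)C(C)C
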